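**Strategy.** Vibsanin E's core is a bicyclo[4.3.1]decane: a cyclohexane whose 1,3-positions (the quaternary C–Me carbon and the ring-fusion CH shared by all three rings) are spanned by the four-carbon, ketone-bearing chain of the cycloheptanone. Both rings are closed at once by a cationic formal [5+2] cycloaddition. A dicobalt-complexed propargylic cation carrying a silyl enol ether (five carbons, quaternary carbon to ketone α-carbon) adds across a tethered vinyl group, joining the bridging CH2 to the quaternary carbon and the ring-fusion CH to the ketone α-carbon. The acyclic precursor comes from dehydrolinalool; one epoxide-derived stereocentre controls both bridgeheads. Pyran closure and side chains follow.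

Key step: step 7

Remark: bicyclic compounds 11–14 are numbered as bicyclo[4.3.1]decanes (C-1 bridgehead CH, C-3 ketone, C-6 quaternary C–Me, C-9 side-chain carbon) and tricyclic compounds as 6-oxatricyclo[6.3.2.0(4,13)]tridecanes (C-1 quaternary C–Me, C-4 and C-13 ring-fusion CH, C-5 CMe2, O-6, C-8 CH next to the C-9 ketone, C-10 and C-11 side-chain carbons, C-12 bridging CH2); the methoxy-bearing centre of 2–9 is carried as a mixture because it is planarised in step 7.

Step 1
Reactants: 1 dehydrolinalool (rac-3,7-dimethyloct-6-en-1-yn-3-ol)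
Product: 2 rac-3-methoxy-3,7-dimethyloct-6-en-1-yne
Conditions: NaH, MeI, THF/DMF, 0 °C to rt
Reagents that add atoms: iodomethane, CI
Why: Williamson etherification of the tertiary propargylic alkoxide installs the methoxy group that later serves as the ionisable leaving group and meanwhile keeps the alcohol from cyclising onto the epoxide.

Step 2
Reactants: 2 rac-3-methoxy-3,7-dimethyloct-6-en-1-yne
Product: 3 (3R)-3-[(3RS)-3-methoxy-3-methylpent-4-yn-1-yl]-2,2-dimethyloxirane
Conditions: D-fructose-derived Shi ketone (30 mol%), KHSO5 (as 2KHSO5·KHSO4·K2SO4), K2CO3, Bu4NHSO4, MeCN/CH2(OMe)2/aq. Na2B4O7 buffer, 0 °C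
Reagents that add atoms: potassium peroxymonosulfate (KHSO5), [K+].[O-]S(=O)(=O)OO
Why: Shi asymmetric epoxidation (chiral dioxirane, spiro transition state) of the only alkene, a trisubstituted one, should give the (R)-epoxide with the D-fructose-derived ketone while the alkyne stays inert.

Step 3
Reactants: 3 (3R)-3-[(3RS)-3-methoxy-3-methylpent-4-yn-1-yl]-2,2-dimethyloxirane; 4 vinylmagnesium bromide
Product: 5 (3R,6RS)-3-ethenyl-6-methoxy-2,6-dimethyloct-7-yn-2-ol
Conditions: vinylMgBr (3 equiv), CuI (10 mol%), THF, −30 to 0 °C; aq. NH4Cl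
Reagents that add atoms: none
Why: Copper-catalysed SN2 opening of the trisubstituted epoxide at its less substituted carbon with inversion should set the (R)-configured vinyl-bearing carbon and free the tertiary alcohol, the alkyne C–H being only deprotonated and restored on work-up.

Step 4
Reactants: 5 (3R,6RS)-3-ethenyl-6-methoxy-2,6-dimethyloct-7-yn-2-ol; 6 N-methoxy-N-methylacetamide
Product: 7 (5RS,8R)-8-ethenyl-9-hydroxy-5-methoxy-5,9-dimethyldec-3-yn-2-one
Conditions: n-BuLi (2.1 equiv), THF, −78 °C; then 6, −78 to 0 °C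
Reagents that add atoms: none
Why: Acylation of the lithium acetylide with the Weinreb amide should stop at the methyl ynone because the chelated tetrahedral adduct survives until work-up, and the lithium alkoxide does not react with the amide.

Step 5
Reactants: 7 (5RS,8R)-8-ethenyl-9-hydroxy-5-methoxy-5,9-dimethyldec-3-yn-2-one
Product: 8 (3R,6RS)-2,9-bis(tert-butyldimethylsilyloxy)-3-ethenyl-6-methoxy-2,6-dimethyldec-9-en-7-yne
Conditions: TBSOTf (2.5 equiv), Et3N, CH2Cl2, −78 to 0 °C
Reagents that add atoms: tert-butyldimethylsilyl trifluoromethanesulfonate, CC(C)(C)[Si](C)(C)OS(=O)(=O)C(F)(F)F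
Why: Silyl triflate/amine soft enolisation should convert the methyl ynone into its 2-silyloxy enyne while the same reagent silylates the hindered tertiary alcohol.

Step 6
Reactants: 8 (3R,6RS)-2,9-bis(tert-butyldimethylsilyloxy)-3-ethenyl-6-methoxy-2,6-dimethyldec-9-en-7-yne
Product: 9 Co2(CO)6 complex of 8 at the C-7/C-8 triple bond
Conditions: Co2(CO)8, CH2Cl2, rt
Reagents that add atoms: dicobalt octacarbonyl, O=C=[Co](=C=O)(=C=O)(=C=O)[Co](=C=O)(=C=O)(=C=O)=C=O
Why: Alkyne complexation with Co2(CO)8 (preparation of a Nicholas precursor) is selective for the triple bond at room temperature and should leave the enol ether and the vinyl group untouched.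

Step 7
Reactants: 9 Co2(CO)6 complex of 8 at the C-7/C-8 triple bond
Product: 11 Co2(CO)6 complex of (1R,6S,9R)-9-[2-(tert-butyldimethylsilyloxy)propan-2-yl]-6-methylbicyclo[4.3.1]dec-4-yn-3-one, via propargylic cation 10 (not isolated)
Conditions: EtAlCl2 (1.5 equiv), CH2Cl2 (0.002 M, slow addition of 9), −78 to −20 °C
Reagents that add atoms: none
Why: Proposed new method: EtAlCl2 removes methoxide to give the Co2(CO)6-stabilised tertiary propargylic cation 10 (Nicholas-type cation), the terminal CH2 of the tethered vinyl group attacks its cationic carbon, and the silyl enol ether carbon captures the positive charge building up at the internal alkene carbon before the silyl group is lost to methoxide, giving the ketone. The closest known reaction type is the stepwise [5+2] cycloaddition of dicobalt-complexed 2-silyloxypent-1-en-3-yn-5-yl cations with enol silyl ethers, together with intramolecular Nicholas alkylation of alkenes; new here is an unactivated monosubstituted alkene as the two-carbon partner in a bridging mode. The cyclohexane closes by 6-endo attack of the vinyl group (Markovnikov, both alkene carbons in the ring) and the seven-membered ring by attack of the enol ether terminus on the ring carbocation with the enol C=C inside the new ring (7-endo), which the bent complexed alkyne (C–C≡C angle near 140°) makes geometrically possible. The quaternary carbon (C-6) and the bridgehead CH (C-1) are controlled by the existing (R)-centre through a chair transition state with the CMe2OTBS group equatorial; the four-carbon bridge can only span cis-1,3-diaxial positions, so the methyl group ends up equatorial and trans to that substituent. The step needs regioselectivity for bond formation at the CH2 terminus (secondary against primary cation), ring closure before hydride shift, proton loss or intermolecular attack of a second enol ether (high dilution, non-nucleophilic medium), and no collapse of the five-carbon unit on itself, which the complexed alkyne excludes because it cannot lie in a five-membered ring. Addition with the alkyne arm equatorial cannot bridge and should revert by fragmentation to the stabilised cation, so that material is funnelled through the productive chair.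

Step 8
Reactants: 11 Co2(CO)6 complex of (1R,6S,9R)-9-[2-(tert-butyldimethylsilyloxy)propan-2-yl]-6-methylbicyclo[4.3.1]dec-4-yn-3-one
Product: 12 (1R,6S,9R)-9-[2-(tert-butyldimethylsilyloxy)propan-2-yl]-6-methylbicyclo[4.3.1]dec-4-en-3-one
Conditions: Bu3SnH, benzene, 65 °C
Reagents that add atoms: none
Why: Reductive decomplexation of a cycloalkyne–Co2(CO)6 complex with the tin hydride delivers two hydrogen atoms syn and should free the (Z)-alkene, here the cyclohept-2-enone, without touching the ketone or the silyl ether.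

Step 9
Reactants: 12 (1R,6S,9R)-9-[2-(tert-butyldimethylsilyloxy)propan-2-yl]-6-methylbicyclo[4.3.1]dec-4-en-3-one
Product: 13 (1R,6S,9R)-9-(2-hydroxypropan-2-yl)-6-methylbicyclo[4.3.1]dec-4-en-3-one
Conditions: HF·pyridine, THF/pyridine, 0 °C to rt
Reagents that add atoms: none
Why: Fluoride-mediated desilylation should free the tertiary alcohol under conditions that leave the enone intact.

Step 10
Reactants: 13 (1R,6S,9R)-9-(2-hydroxypropan-2-yl)-6-methylbicyclo[4.3.1]dec-4-en-3-one
Product: 15 (1S,4R,8S,13S)-1,5,5-trimethyl-6-oxatricyclo[6.3.2.0(4,13)]tridec-10-en-9-one, via exo-methylene ketone 14 (not isolated)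
Conditions: (CH2O)n, PhNHMe·CF3CO2H, THF, reflux; then DBU (cat.), rt
Reagents that add atoms: paraformaldehyde (as formaldehyde), C=O
Why: Mannich-type α-methylenation can only take place at the single enolisable CH2 (C-2 of 13), and the exo-methylene ketone 14 should be trapped by 6-endo-trig oxa-Michael addition of the tertiary alcohol, protonation of the epimerisable α-carbon giving the cis ring fusion that the bridged skeleton enforces.

Step 11
Reactants: 15 (1S,4R,8S,13S)-1,5,5-trimethyl-6-oxatricyclo[6.3.2.0(4,13)]tridec-10-en-9-one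
Product: 17 (1S,4R,8S,13S)-10-bromo-1,5,5-trimethyl-6-oxatricyclo[6.3.2.0(4,13)]tridec-10-en-9-one, via dibromide 16 (not isolated)
Conditions: Br2, CH2Cl2, −78 °C; then Et3N, 0 °C
Reagents that add atoms: bromine, BrBr
Why: Electrophilic bromine addition to the enone followed by E1cB loss of HBr (acidic α-H, β-bromide) should give the α-bromo enone, a route chosen because the neopentyl β-carbon resists nucleophile-triggered α-halogenation.

Step 12
Reactants: 17 (1S,4R,8S,13S)-10-bromo-1,5,5-trimethyl-6-oxatricyclo[6.3.2.0(4,13)]tridec-10-en-9-one; 18 tributyl(2-methylprop-2-en-1-yl)stannane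
Product: 19 (1S,4R,8S,13S)-1,5,5-trimethyl-10-(2-methylprop-2-en-1-yl)-6-oxatricyclo[6.3.2.0(4,13)]tridec-10-en-9-one
Conditions: Pd2(dba)3 (5 mol%), AsPh3, CuI, DMF, 60 °C
Reagents that add atoms: none
Why: Stille coupling of the α-bromo enone with the allylic stannane should install the methallyl group as a masked acetonyl group, the identical allyl termini making allylic transposition irrelevant.

Step 13
Reactants: 19 (1S,4R,8S,13S)-1,5,5-trimethyl-10-(2-methylprop-2-en-1-yl)-6-oxatricyclo[6.3.2.0(4,13)]tridec-10-en-9-one; 4 vinylmagnesium bromide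
Product: 21 (1S,4R,8S,10S,11S,13S)-11-ethenyl-1,5,5-trimethyl-10-(2-methylprop-2-en-1-yl)-6-oxatricyclo[6.3.2.0(4,13)]tridecan-9-one, via magnesium enolate 20 (not isolated)
Conditions: vinylMgBr (4 equiv), CuBr·SMe2 (2 equiv), THF, −78 to −40 °C; then sat. aq. NH4Cl/THF, −78 to 0 °C
Reagents that add atoms: none
Why: Conjugate addition of the cuprate (CH2=CH)2CuMgBr should occur on the convex face of the enone (away from the cyclohexane bridge, syn to the C-1 methyl group), and kinetic protonation of enolate 20 from the same open face should place the methallyl group on the concave side, trans to the vinyl group.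

Step 14
Reactants: 21 (1S,4R,8S,10S,11S,13S)-11-ethenyl-1,5,5-trimethyl-10-(2-methylprop-2-en-1-yl)-6-oxatricyclo[6.3.2.0(4,13)]tridecan-9-one
Product: 23 (1S,4R,8S,10S,11S,13S)-1,5,5-trimethyl-9-oxo-10-(2-oxopropyl)-6-oxatricyclo[6.3.2.0(4,13)]tridecane-11-carbaldehyde, via bis-ozonide 22 (not isolated)
Conditions: O3, CH2Cl2, −78 °C; then PPh3, −78 °C to rt
Reagents that add atoms: ozone, [O-][O+]=O
Why: Ozonolysis with reductive work-up should cleave both terminal alkenes at once, the 1,1-disubstituted one to the acetonyl ketone and the vinyl group to the aldehyde, under neutral conditions that spare the two α-stereocentres.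

Step 15
Reactants: 23 (1S,4R,8S,10S,11S,13S)-1,5,5-trimethyl-9-oxo-10-(2-oxopropyl)-6-oxatricyclo[6.3.2.0(4,13)]tridecane-11-carbaldehyde; 24 2-(dichloromethyl)-4,4,5,5-tetramethyl-1,3,2-dioxaborolane
Product: 25 (1S,4R,8S,10S,11S,13S)-1,5,5-trimethyl-10-(2-oxopropyl)-11-[(E)-2-(4,4,5,5-tetramethyl-1,3,2-dioxaborolan-2-yl)ethenyl]-6-oxatricyclo[6.3.2.0(4,13)]tridecan-9-one
Conditions: CrCl2 (8 equiv), LiI, THF, rt
Reagents that add atoms: none
Why: Takai–Utimoto-type boron olefination through a geminal dichromium reagent is (E)-selective and should react with the aldehyde much faster than with either ketone.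

Step 16
Reactants: 25 (1S,4R,8S,10S,11S,13S)-1,5,5-trimethyl-10-(2-oxopropyl)-11-[(E)-2-(4,4,5,5-tetramethyl-1,3,2-dioxaborolan-2-yl)ethenyl]-6-oxatricyclo[6.3.2.0(4,13)]tridecan-9-one
Product: 26 potassium trifluoro{(E)-2-[(1S,4R,8S,10S,11S,13S)-1,5,5-trimethyl-9-oxo-10-(2-oxopropyl)-6-oxatricyclo[6.3.2.0(4,13)]tridecan-11-yl]ethenyl}borate
Conditions: KHF2, MeOH/H2O, rt
Reagents that add atoms: potassium hydrogen difluoride, [K+].[F-].F
Why: Ligand exchange of the pinacol boronate with KHF2 should give the alkenyltrifluoroborate with retention of the double-bond geometry.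

Step 17
Reactants: 26 potassium trifluoro{(E)-2-[(1S,4R,8S,10S,11S,13S)-1,5,5-trimethyl-9-oxo-10-(2-oxopropyl)-6-oxatricyclo[6.3.2.0(4,13)]tridecan-11-yl]ethenyl}borate; 27 3-methylbut-2-enoic acid
Product: 28 vibsanin E
Conditions: CuBr (10 mol%), DMAP (20 mol%), 4 Å MS, O2 (1 atm), MeCN, 40 °C
Reagents that add atoms: none
Why: Copper-catalysed oxidative C–O coupling (Chan–Lam type) of the alkenyltrifluoroborate with the carboxylic acid should form the enol ester with retention of the (E)-geometry under conditions mild enough for the β-alkoxy ketone and the 1,4-diketone.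

**Compound list**

1 | dehydrolinalool (rac-3,7-dimethyloct-6-en-1-yn-3-ol) | C#CC(C)(O)CCC=C(C)C | starting material
2 | rac-3-methoxy-3,7-dimethyloct-6-en-1-yne | C#CC(C)(OC)CCC=C(C)C | intermediate
3 | (3R)-3-[(3RS)-3-methoxy-3-methylpent-4-yn-1-yl]-2,2-dimethyloxirane | C#CC(C)(OC)CC[C@H]1OC1(C)C | intermediate
4 | vinylmagnesium bromide | C=C[Mg]Br | starting material
5 | (3R,6RS)-3-ethenyl-6-methoxy-2,6-dimethyloct-7-yn-2-ol | C#CC(C)(OC)CC[C@H](C=C)C(C)(C)O | intermediate
6 | N-methoxy-N-methylacetamide | CC(=O)N(C)OC | starting material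
7 | (5RS,8R)-8-ethenyl-9-hydroxy-5-methoxy-5,9-dimethyldec-3-yn-2-one | CC(=O)C#CC(C)(OC)CC[C@H](C=C)C(C)(C)O | intermediate
8 | (3R,6RS)-2,9-bis(tert-butyldimethylsilyloxy)-3-ethenyl-6-methoxy-2,6-dimethyldec-9-en-7-yne | C=C(O[Si](C)(C)C(C)(C)C)C#CC(C)(OC)CC[C@H](C=C)C(C)(C)O[Si](C)(C)C(C)(C)C | intermediate
9 | Co2(CO)6 complex of 8 (dicobalt unit bridging the C-7/C-8 triple bond) | C=C(O[Si](C)(C)C(C)(C)C)C12[Co]3(=C=O)(=C=O)(=C=O)[Co]1(=C=O)(=C=O)(=C=O)C23C(C)(OC)CC[C@H](C=C)C(C)(C)O[Si](C)(C)C(C)(C)C | intermediate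
10 | Co2(CO)6-stabilised tertiary propargylic cation formed from 9 by loss of methoxide | C=C(O[Si](C)(C)C(C)(C)C)C12[Co]3(=C=O)(=C=O)(=C=O)[Co]1(=C=O)(=C=O)(=C=O)C23[C+](C)CC[C@H](C=C)C(C)(C)O[Si](C)(C)C(C)(C)C | intermediate
11 | Co2(CO)6 complex of (1R,6S,9R)-9-[2-(tert-butyldimethylsilyloxy)propan-2-yl]-6-methylbicyclo[4.3.1]dec-4-yn-3-one | O=C1C[C@H]2C[C@](C)(CC[C@H]2C(C)(C)O[Si](C)(C)C(C)(C)C)C34[Co]5(=C=O)(=C=O)(=C=O)[Co]3(=C=O)(=C=O)(=C=O)C145 | intermediate
12 | (1R,6S,9R)-9-[2-(tert-butyldimethylsilyloxy)propan-2-yl]-6-methylbicyclo[4.3.1]dec-4-en-3-one | O=C1C[C@H]2C[C@](C)(CC[C@H]2C(C)(C)O[Si](C)(C)C(C)(C)C)C=C1 | intermediate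
13 | (1R,6S,9R)-9-(2-hydroxypropan-2-yl)-6-methylbicyclo[4.3.1]dec-4-en-3-one | O=C1C[C@H]2C[C@](C)(CC[C@H]2C(C)(C)O)C=C1 | intermediate
14 | (1S,6S,9R)-9-(2-hydroxypropan-2-yl)-6-methyl-2-methylidenebicyclo[4.3.1]dec-4-en-3-one | O=C1C(=C)[C@H]2C[C@](C)(CC[C@H]2C(C)(C)O)C=C1 | intermediate
15 | (1S,4R,8S,13S)-1,5,5-trimethyl-6-oxatricyclo[6.3.2.0(4,13)]tridec-10-en-9-one | C=1C(=O)[C@@H]2COC(C)(C)[C@@H]3CC[C@@](C)(C[C@@H]32)C=1 | intermediate
16 | trans-10,11-dibromo-1,5,5-trimethyl-6-oxatricyclo[6.3.2.0(4,13)]tridecan-9-one (other centres as in 15; the two CHBr centres not assigned) | BrC1C(=O)[C@@H]2COC(C)(C)[C@@H]3CC[C@@](C)(C[C@@H]32)C1Br | intermediate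
17 | (1S,4R,8S,13S)-10-bromo-1,5,5-trimethyl-6-oxatricyclo[6.3.2.0(4,13)]tridec-10-en-9-one | BrC=1C(=O)[C@@H]2COC(C)(C)[C@@H]3CC[C@@](C)(C[C@@H]32)C=1 | intermediate
18 | tributyl(2-methylprop-2-en-1-yl)stannane | C=C(C)C[Sn](CCCC)(CCCC)CCCC | starting material
19 | (1S,4R,8S,13S)-1,5,5-trimethyl-10-(2-methylprop-2-en-1-yl)-6-oxatricyclo[6.3.2.0(4,13)]tridec-10-en-9-one | C=C(C)CC=1C(=O)[C@@H]2COC(C)(C)[C@@H]3CC[C@@](C)(C[C@@H]32)C=1 | intermediate
20 | bromomagnesium enolate (C-9/C-10) of 21 | C=C(C)CC1=C(O[Mg]Br)[C@@H]2COC(C)(C)[C@@H]3CC[C@@](C)(C[C@@H]32)[C@H]1C=C | intermediate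
21 | (1S,4R,8S,10S,11S,13S)-11-ethenyl-1,5,5-trimethyl-10-(2-methylprop-2-en-1-yl)-6-oxatricyclo[6.3.2.0(4,13)]tridecan-9-one | C=C(C)C[C@@H]1C(=O)[C@@H]2COC(C)(C)[C@@H]3CC[C@@](C)(C[C@@H]32)[C@H]1C=C | intermediate
22 | bis-ozonide of 21 (a 1,2,4-trioxolane in place of each C=C; trioxolane centres not assigned) | CC4(C[C@@H]1C(=O)[C@@H]2COC(C)(C)[C@@H]3CC[C@@](C)(C[C@@H]32)[C@H]1C5OCOO5)OCOO4 | intermediate
23 | (1S,4R,8S,10S,11S,13S)-1,5,5-trimethyl-9-oxo-10-(2-oxopropyl)-6-oxatricyclo[6.3.2.0(4,13)]tridecane-11-carbaldehyde | CC(=O)C[C@@H]1C(=O)[C@@H]2COC(C)(C)[C@@H]3CC[C@@](C)(C[C@@H]32)[C@H]1C=O | intermediate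
24 | 2-(dichloromethyl)-4,4,5,5-tetramethyl-1,3,2-dioxaborolane | ClC(Cl)B1OC(C)(C)C(C)(C)O1 | starting material
25 | (1S,4R,8S,10S,11S,13S)-1,5,5-trimethyl-10-(2-oxopropyl)-11-[(E)-2-(4,4,5,5-tetramethyl-1,3,2-dioxaborolan-2-yl)ethenyl]-6-oxatricyclo[6.3.2.0(4,13)]tridecan-9-one | CC(=O)C[C@@H]1C(=O)[C@@H]2COC(C)(C)[C@@H]3CC[C@@](C)(C[C@@H]32)[C@H]1/C=C/B1OC(C)(C)C(C)(C)O1 | intermediate
26 | potassium trifluoro{(E)-2-[(1S,4R,8S,10S,11S,13S)-1,5,5-trimethyl-9-oxo-10-(2-oxopropyl)-6-oxatricyclo[6.3.2.0(4,13)]tridecan-11-yl]ethenyl}borate | CC(=O)C[C@@H]1C(=O)[C@@H]2COC(C)(C)[C@@H]3CC[C@@](C)(C[C@@H]32)[C@H]1/C=C/[B-](F)(F)F.[K+] | intermediate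
27 | 3-methylbut-2-enoic acid | CC(C)=CC(=O)O | starting material
28 | vibsanin E, (E)-2-[(1S,4R,8S,10S,11S,13S)-1,5,5-trimethyl-9-oxo-10-(2-oxopropyl)-6-oxatricyclo[6.3.2.0(4,13)]tridecan-11-yl]ethenyl 3-methylbut-2-enoate | CC(=O)C[C@@H]1C(=O)[C@@H]2COC(C)(C)[C@@H]3CC[C@@](C)(C[C@@H]32)[C@H]1/C=C/OC(=O)C=C(C)C | target

**Step count and risks**

Total step count: 17. Longest linear sequence: 17 steps (from 1).

The three steps most likely to fail:

Step 7 (Proposed new method). The monosubstituted alkene is a weak nucleophile. Intermolecular attack of the silyl enol ether of a second molecule on the cation, proton loss from the cation to an enyne, or hydride shift and chloride capture at the secondary cationic carbon may outrun closure of the seven-membered ring. The fallback changes the two-carbon partner to the class for which this cycloaddition is established, and sets out from 7. Tsuji–Wacker oxidation (PdCl2 cat., CuCl, O2, DMF/H2O) of the vinyl group would give the methyl ketone, diketone F1. TBSOTf/Et3N would give the tris-silyl derivative F2 (tertiary silyl ether and both terminal silyl enol ethers), and Co2(CO)8 would give the alkyne complex F3. EtAlCl2 would then effect the cycloaddition with an enol silyl ether as the nucleophilic two-carbon unit, through a silyloxocarbenium ion instead of a secondary cation, to give the bridgehead silyl ether F4. DBU would eliminate silanol from this β-silyloxy ketone to give the bridgehead enone F5 while the complexed alkyne stays protected. Conjugate reduction with [(Ph3P)CuH]6 would come back to the route at 11.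

Step 13. Conjugate addition at the neopentyl β-carbon of the α-substituted enone may be too slow, so that carbonyl addition or enolisation takes over; protonation from the concave face would give the C-10 epimer. The fallback sets out from 19. Hosomi–Sakurai allylation (allyltrimethylsilane, TiCl4, CH2Cl2, −78 °C; protonation of the titanium enolate on quenching) would give the allyl ketone F6. [Ir(cod)(PMePh2)2]PF6 activated with H2 would isomerise the monosubstituted allyl group to the (E)-propenyl group faster than the 1,1-disubstituted methallyl group, giving the propenyl ketone F7. Ozonolysis (O3; then PPh3) of both alkenes would come back to the route at 23. The C-10 configuration would still rest on protonation from the open face.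

Step 17. Protodeboronation of 26, or aldol and epimerisation chemistry of the 1,4-diketone under the copper/DMAP conditions, may erode the coupling. The fallback sets out from 23 and reaches 28 directly. Wittig olefination with the ylide made in the flask from [(3-methylbut-2-enoyloxy)methyl]triphenylphosphonium chloride and NaN(SiMe3)2 (THF, −78 °C) would give the enol ester as an (E)/(Z) mixture, from which the (E)-isomer 28 would be separated. This fallback makes no new isolated compound.

**Further compounds**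

F1 | step 7 | 8-acetyl-9-hydroxy-5-methoxy-5,9-dimethyldec-3-yn-2-one (vinyl group of 7 oxidised to acetyl; configuration as in 7) | CC(=O)C#CC(C)(OC)CC[C@H](C(C)=O)C(C)(C)O
F2 | step 7 | tris(tert-butyldimethylsilyl) derivative of F1 (tertiary silyl ether and both terminal silyl enol ethers) | C=C(O[Si](C)(C)C(C)(C)C)C#CC(C)(OC)CC[C@H](C(=C)O[Si](C)(C)C(C)(C)C)C(C)(C)O[Si](C)(C)C(C)(C)C
F3 | step 7 | Co2(CO)6 complex of F2 at the triple bond | C=C(O[Si](C)(C)C(C)(C)C)C12[Co]3(=C=O)(=C=O)(=C=O)[Co]1(=C=O)(=C=O)(=C=O)C23C(C)(OC)CC[C@H](C(=C)O[Si](C)(C)C(C)(C)C)C(C)(C)O[Si](C)(C)C(C)(C)C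
F4 | step 7 | Co2(CO)6 complex of 1-(tert-butyldimethylsilyloxy)-9-[2-(tert-butyldimethylsilyloxy)propan-2-yl]-6-methylbicyclo[4.3.1]dec-4-yn-3-one (skeleton and configuration as in 11) | O=C1C[C@@]2(O[Si](C)(C)C(C)(C)C)C[C@](C)(CC[C@H]2C(C)(C)O[Si](C)(C)C(C)(C)C)C34[Co]5(=C=O)(=C=O)(=C=O)[Co]3(=C=O)(=C=O)(=C=O)C145
F5 | step 7 | Co2(CO)6 complex of 9-[2-(tert-butyldimethylsilyloxy)propan-2-yl]-6-methylbicyclo[4.3.1]dec-1-en-4-yn-3-one | O=C1C=C2C[C@](C)(CC[C@H]2C(C)(C)O[Si](C)(C)C(C)(C)C)C34[Co]5(=C=O)(=C=O)(=C=O)[Co]3(=C=O)(=C=O)(=C=O)C145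
F6 | step 13 | 1,5,5-trimethyl-10-(2-methylprop-2-en-1-yl)-11-(prop-2-en-1-yl)-6-oxatricyclo[6.3.2.0(4,13)]tridecan-9-one (configuration as in 21) | C=C(C)C[C@@H]1C(=O)[C@@H]2COC(C)(C)[C@@H]3CC[C@@](C)(C[C@@H]32)[C@H]1CC=C
F7 | step 13 | 1,5,5-trimethyl-10-(2-methylprop-2-en-1-yl)-11-[(E)-prop-1-en-1-yl]-6-oxatricyclo[6.3.2.0(4,13)]tridecan-9-one (configuration as in 21) | C=C(C)C[C@@H]1C(=O)[C@@H]2COC(C)(C)[C@@H]3CC[C@@](C)(C[C@@H]32)[C@H]1/C=C/C
F0 | step 17 | none | none
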